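The route rests on disconnecting the C5–C6 bond of the seven-membered ring (C4–C5–C6–C7–C8–C9–C10). The C6 oxymethyl carbon and the C9 oxygen sit cis across that ring, so they are carried as one δ-lactone (C9–O–CO–C6–C7–C8). This lactone hangs from C10 of a bicyclo[3.1.1]heptan-6-one whose carbonyl is C5 of the cyclobutane C4–C5–C11–C10. Enolising the lactone and adding its α-carbon C6 to the non-enolisable C5 ketone closes the carbocyclic seven-membered ring and sets C5 and quaternary C6 in one operation. The precursor already holds the C3 methyl and the C9 centre in their final configurations and C1 as a protected alcohol.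

Key step: step 14

Remark: carbons keep longipinane locants throughout (C1 later ketone, C3 methyl-bearing, C4/C11 bridgeheads, C5/C10 one-carbon bridges, C6–C9 seven-ring carbons); the C9 ester is the (Z)-2-methylbut-2-enoate (angelate) and the C6 oxymethyl ester the (E)-isomer (tiglate); (R)-methyl hydrogen 3-methylglutarate 5 is assumed to be purchasable, so the C3 methyl is present in the key-step precursor as a spectator and the C1 oxygen is carried as a methoxymethyl ether.

Step 1
Reactants: 1 prop-2-yn-1-ol
Product: 3 (E)-3-iodo-2-methylprop-2-en-1-ol, via alkenylalane 2 (not isolated)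
Conditions: AlMe3 (3 equiv), Cp2ZrCl2 (0.25 equiv), CH2Cl2, 0 °C → rt; then I2, THF, −30 → 0 °C
Reagents that add atoms: trimethylaluminium, C[Al](C)C; iodine, II
Why: Zirconium-catalysed Negishi carboalumination adds methyl and aluminium syn across the alkyne with aluminium at the terminal carbon, and iodinolysis of the C–Al bond with retention should give the (E)-iodide in which iodine is cis to the methyl group.

Step 2
Reactants: 3 (E)-3-iodo-2-methylprop-2-en-1-ol
Product: 4 tert-butyl{[(E)-3-iodo-2-methylprop-2-en-1-yl]oxy}dimethylsilane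
Conditions: TBSCl, imidazole, CH2Cl2, rt
Reagents that add atoms: tert-butyl(chloro)dimethylsilane, CC(C)(C)[Si](C)(C)Cl
Why: Routine imidazole-mediated silylation of a primary alcohol, which leaves the vinyl iodide and its geometry untouched.

Step 3
Reactants: 4 tert-butyl{[(E)-3-iodo-2-methylprop-2-en-1-yl]oxy}dimethylsilane; 5 (3R)-5-methoxy-3-methyl-5-oxopentanoic acid
Product: 9 methyl (3R,6E)-8-[(tert-butyldimethylsilyl)oxy]-3,7-dimethyl-5-oxooct-6-enoate, via acid chloride 6 (not isolated), via alkenyllithium 7 (not isolated), via alkenylzinc chloride 8 (not isolated)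
Conditions: 5, (COCl)2, cat. DMF, CH2Cl2, 0 °C → rt, evaporation; 4, t-BuLi (2 equiv), Et2O, −78 °C, then ZnCl2, THF, −78 → 0 °C; then 6, Pd(PPh3)4 (5 mol %), THF, 0 °C → rt
Reagents that add atoms: none
Why: Negishi acyl cross-coupling, in which iodine–lithium exchange and transmetalation to zinc retain the alkene geometry and the alkenylzinc reacts under Pd(PPh3)4 catalysis with the acid chloride only, sparing the methyl ester and the remote C3 centre.

Step 4
Reactants: 9 methyl (3R,6E)-8-[(tert-butyldimethylsilyl)oxy]-3,7-dimethyl-5-oxooct-6-enoate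
Product: 10 methyl (3R,5S,6E)-8-[(tert-butyldimethylsilyl)oxy]-5-hydroxy-3,7-dimethyloct-6-enoate
Conditions: (R)-2-methyl-CBS-oxazaborolidine (0.3 equiv), catecholborane, toluene, −78 °C; MeOH quench
Reagents that add atoms: none
Why: Corey–Bakshi–Shibata reduction in which the alkenyl group acts as the large substituent, so the (R)-oxazaborolidine should deliver hydride to give the (5S)-allylic alcohol (C1 of the skeleton) under reagent control, with catecholborane at −78 °C avoiding hydroboration of the alkene.

Step 5
Reactants: 10 methyl (3R,5S,6E)-8-[(tert-butyldimethylsilyl)oxy]-5-hydroxy-3,7-dimethyloct-6-enoate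
Product: 11 methyl (3R,5S,6E)-8-[(tert-butyldimethylsilyl)oxy]-5-(methoxymethoxy)-3,7-dimethyloct-6-enoate
Conditions: MOMCl, i-Pr2NEt, CH2Cl2, 0 °C → rt
Reagents that add atoms: chloromethyl methyl ether, COCCl
Why: O-Alkylation with the chloromethyl ether under amine base protects the allylic alcohol without lactonisation onto the ester, and the small methoxymethyl ether survives every later reagent and cannot migrate to a neighbouring alkoxide.

Step 6
Reactants: 11 methyl (3R,5S,6E)-8-[(tert-butyldimethylsilyl)oxy]-5-(methoxymethoxy)-3,7-dimethyloct-6-enoate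
Product: 12 (3R,5S,6E)-8-[(tert-butyldimethylsilyl)oxy]-5-(methoxymethoxy)-3,7-dimethyloct-6-enoic acid
Conditions: LiOH·H2O, THF/MeOH/H2O, rt; then 1 M HCl to pH 4
Reagents that add atoms: lithium hydroxide, [Li+].[OH-]
Why: Plain saponification of the methyl ester, to which the silyl ether, the acetal and both stereocentres are inert at room temperature.

Step 7
Reactants: 12 (3R,5S,6E)-8-[(tert-butyldimethylsilyl)oxy]-5-(methoxymethoxy)-3,7-dimethyloct-6-enoic acid
Product: 15 silyloxymethyl bicyclo[3.1.1]heptan-6-one (C1-OMOM; C3-methyl; C10-methyl), via acid chloride 13 (not isolated), via ketene 14 (not isolated)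
Conditions: 1-chloro-N,N,2-trimethylprop-1-en-1-amine, CH2Cl2, 0 °C → rt; then slow addition to Et3N (5 equiv), toluene, 110 °C (0.01 M)
Reagents that add atoms: none
Why: Intramolecular ketene–alkene [2+2] cycloaddition in which the ketene carbonyl carbon (C5) bonds to the less substituted alkene carbon C11 and C4 to the cation-stabilising C10, giving the bridged bicyclo[3.1.1] ketone; suprafacial addition to the (E)-alkene places the C10 methyl syn to the C1–C3 bridge, and allylic 1,3-strain at C1 together with the C3 methyl avoiding the C10 methyl should put both substituents on the side of the carbonyl bridge, which fixes C4, C10 and C11 in the required absolute sense.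

Step 8
Reactants: 15 silyloxymethyl bicyclo[3.1.1]heptan-6-one
Product: 16 hydroxymethyl bicyclo[3.1.1]heptan-6-one
Conditions: HF·pyridine, pyridine, THF, 0 °C → rt
Reagents that add atoms: none
Why: Fluoride cleavage of the primary silyl ether, to which the acetal and the non-enolisable cyclobutanone are stable.

Step 9
Reactants: 16 hydroxymethyl bicyclo[3.1.1]heptan-6-one
Product: 17 C9 aldehyde
Conditions: Dess–Martin periodinane, NaHCO3, CH2Cl2, rt
Reagents that add atoms: none
Why: Dess–Martin oxidation under buffered conditions gives the neopentyl aldehyde, which has no α-hydrogen and cannot epimerise.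

Step 10
Reactants: 17 C9 aldehyde
Product: 19 (9R)-homoallylic alcohol, via borinate ester 18 (not isolated)
Conditions: (+)-Ipc2B(allyl), Et2O, −78 °C; then ethanolamine, rt
Reagents that add atoms: (+)-B-allyldiisopinocampheylborane, C=CCB([C@H]1C[C@H]2C[C@@H]([C@@H]1C)C2(C)C)[C@H]1C[C@H]2C[C@@H]([C@@H]1C)C2(C)C
Why: Brown allylboration through a chair-like six-membered transition state, in which the reagent derived from (−)-α-pinene adds to the Re face of the aldehyde and should give the (9R)-carbinol under reagent control, the hindered ketone being left alone at −78 °C and the peroxide-free work-up sparing the cyclobutanone from Baeyer–Villiger oxidation.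

Step 11
Reactants: 19 (9R)-homoallylic alcohol; 20 methacryloyl chloride
Product: 21 (9R)-methacrylate
Conditions: Et3N, DMAP (cat.), CH2Cl2, 0 °C → rt
Reagents that add atoms: none
Why: DMAP-catalysed acylation of the secondary alcohol with the acid chloride, which touches no stereocentre.

Step 12
Reactants: 21 (9R)-methacrylate
Product: 22 α-methyl-α,β-unsaturated δ-lactone
Conditions: second-generation Grubbs catalyst RuCl2(=CHPh)(PCy3)(H2IMes) (5 mol %), toluene, 80 °C (0.005 M)
Reagents that add atoms: none
Why: Ring-closing olefin metathesis between the methacrylate and the terminal alkene releases ethene and closes the six-membered unsaturated lactone, a standard construction of such dihydropyranones.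

Step 13
Reactants: 22 α-methyl-α,β-unsaturated δ-lactone
Product: 23 saturated 3-methyl-δ-lactone on C10 of the bicyclo[3.1.1]heptan-6-one (key-step precursor; both C6 epimers)
Conditions: H2 (1 atm), Pd/C (10 wt %), EtOAc, rt
Reagents that add atoms: none
Why: Heterogeneous catalytic hydrogenation saturates the conjugated alkene while ketone, acetal and lactone survive, and the mixture of epimers at the lactone α-carbon C6 is harmless because both give the same enolate.

Step 14
Reactants: 23 saturated 3-methyl-δ-lactone on C10 of the bicyclo[3.1.1]heptan-6-one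
Product: 26 lactone-bridged tricyclic C5 tertiary alcohol, via lithium enolate 24 (not isolated), via lithium aldolate 25 (not isolated)
Conditions: LiN(SiMe3)2 (1.2 equiv), THF, −78 °C (0.02 M); then sat. aq. NH4Cl at −78 °C
Reagents that add atoms: none
Why: LiN(SiMe3)2 removes the only acidic hydrogen of 23, the lactone α-hydrogen on C6 (both carbons flanking the ketone are bridgeheads, and this base has no β-hydrogen to reduce the strained carbonyl), and the enolate carbon adds to the C5 carbonyl in an intramolecular aldol addition, the closest known type being ester-enolate addition to a cyclobutanone. The closure is 7-exo-trig and forms the carbocycle C4–C5–C6–C7–C8–C9–C10, the lactone becoming a bridged boat within a bicyclo[3.2.2] unit. At C5 the tether hangs from the C10 substituent that points away from the C1–C3 bridge, so C6 can reach only that face of the carbonyl and the hydroxyl is forced to the side of the C1–C3 bridge. At C6 the new bond must be cis to the C9–C10 bond on the lactone ring, so the (9R) centre alone fixes the quaternary configuration and both C6 epimers of 23 converge. The step needs chemoselective enolisation, secured by the non-enolisable ketone, and an adduct that does not revert, secured by relief of cyclobutanone carbonyl strain, by lithium chelation between the new alkoxide and the C1 acetal oxygens and by a cold quench.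

Step 15
Reactants: 26 lactone-bridged tricyclic C5 tertiary alcohol
Product: 29 C5 O-alkyl S-methyl xanthate, via potassium alkoxide 27 (not isolated), via potassium xanthate 28 (not isolated)
Conditions: KN(SiMe3)2, THF, −78 °C; CS2, −78 → −40 °C; MeI, → 0 °C
Reagents that add atoms: carbon disulfide, S=C=S; iodomethane, CI
Why: Xanthate formation, the first half of a Barton–McCombie deoxygenation, in which the potassium alkoxide adds to the small electrophile CS2 and is S-methylated; the tertiary xanthate cannot undergo syn-elimination because its only β-hydrogens are at bridgeheads, and at −78 °C the alkoxide is the same aldolate that persists in step 14.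

Step 16
Reactants: 29 C5 O-alkyl S-methyl xanthate
Product: 30 C5-deoxy bridged lactone
Conditions: Bu3SnH (3 equiv), AIBN (cat.), toluene, 110 °C
Reagents that add atoms: none
Why: Barton–McCombie radical chain reduction, in which stannyl radical addition to the thiocarbonyl group and C5–O scission give a tertiary cyclobutyl radical that takes hydrogen from Bu3SnH on the only open face (syn to the C1–C3 bridge), the C6 bond being held on the other face by the ring, so the C5 configuration of the target results.

Step 17
Reactants: 30 C5-deoxy bridged lactone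
Product: 31 C9-hydroxy C6-hydroxymethyl diol
Conditions: LiAlH4, THF, 0 °C → reflux; then H2O, aq. NaOH
Reagents that add atoms: none
Why: Hydride reduction of the lactone with LiAlH4 opens it to the primary alcohol on C6 and the secondary alcohol on C9 without touching a stereocentre, the acetal being inert.

Step 18
Reactants: 31 C9-hydroxy C6-hydroxymethyl diol; 32 (E)-2-methylbut-2-enoyl chloride (tigloyl chloride)
Product: 33 primary tiglate
Conditions: pyridine, DMAP (cat.), CH2Cl2, −20 → 0 °C
Reagents that add atoms: none
Why: Chemoselective acylation, since the primary alcohol reacts with the acid chloride far faster than the secondary C9 alcohol next to quaternary C10, and the (E)-acyl group is configurationally stable.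

Step 19
Reactants: 33 primary tiglate; 34 (Z)-2-methylbut-2-enoic acid (angelic acid)
Product: 36 MOM-protected tiglate angelate, via mixed anhydride 35 (not isolated)
Conditions: 34, 2,4,6-Cl3C6H2COCl, Et3N, toluene, rt; then 33, 80 °C
Reagents that add atoms: none
Why: Yamaguchi-type esterification through the 2,4,6-trichlorobenzoyl mixed anhydride, run without a nucleophilic catalyst, acylates hindered secondary alcohols with the (Z)-acid without isomerisation to the (E)-ester, and C9 keeps its configuration because its C–O bond is not broken.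

Step 20
Reactants: 36 MOM-protected tiglate angelate
Product: 37 C1 alcohol
Conditions: Me2BBr, CH2Cl2, −78 °C; then NaHCO3, THF/H2O
Reagents that add atoms: none
Why: Lewis-acid acetal cleavage, in which Me2BBr opens the methoxymethyl ether at −78 °C and the bromomethyl ether hydrolyses on work-up, while both unsaturated esters are left unchanged.

Step 21
Reactants: 37 C1 alcohol
Product: 38 CNP0276938.2
Conditions: Dess–Martin periodinane, NaHCO3, CH2Cl2, rt
Reagents that add atoms: none
Why: Dess–Martin oxidation of the secondary C1 alcohol gives the ketone; C11 is a bridgehead and C3 is β to the carbonyl, so no centre can epimerise, and the two enoate esters are untouched.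

Compound list
1 | prop-2-yn-1-ol | C#CCO | starting material
2 | dimethyl[(E)-3-(dimethylalumanyloxy)-2-methylprop-1-enyl]alumane (Al cis to CH3) | C/C(=C\[Al](C)C)CO[Al](C)C | intermediate
3 | (E)-3-iodo-2-methylprop-2-en-1-ol (I cis to CH3) | C/C(=C\I)CO | intermediate
4 | tert-butyl{[(E)-3-iodo-2-methylprop-2-en-1-yl]oxy}dimethylsilane | C/C(=C\I)CO[Si](C)(C)C(C)(C)C | intermediate
5 | (3R)-5-methoxy-3-methyl-5-oxopentanoic acid ((R)-methyl hydrogen 3-methylglutarate) | COC(=O)C[C@H](C)CC(=O)O | starting material
6 | methyl (3S)-5-chloro-3-methyl-5-oxopentanoate | COC(=O)C[C@H](C)CC(=O)Cl | intermediate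
7 | (E)-[3-(tert-butyldimethylsilyloxy)-2-methylprop-1-enyl]lithium | C/C(=C\[Li])CO[Si](C)(C)C(C)(C)C | intermediate
8 | (E)-[3-(tert-butyldimethylsilyloxy)-2-methylprop-1-enyl]zinc chloride | C/C(=C\[Zn]Cl)CO[Si](C)(C)C(C)(C)C | intermediate
9 | methyl (3R,6E)-8-[(tert-butyldimethylsilyl)oxy]-3,7-dimethyl-5-oxooct-6-enoate | COC(=O)C[C@H](C)CC(=O)/C=C(\C)CO[Si](C)(C)C(C)(C)C | intermediate
10 | methyl (3R,5S,6E)-8-[(tert-butyldimethylsilyl)oxy]-5-hydroxy-3,7-dimethyloct-6-enoate | COC(=O)C[C@H](C)C[C@H](O)/C=C(\C)CO[Si](C)(C)C(C)(C)C | intermediate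
11 | methyl (3R,5S,6E)-8-[(tert-butyldimethylsilyl)oxy]-5-(methoxymethoxy)-3,7-dimethyloct-6-enoate | COC(=O)C[C@H](C)C[C@H](OCOC)/C=C(\C)CO[Si](C)(C)C(C)(C)C | intermediate
12 | (3R,5S,6E)-8-[(tert-butyldimethylsilyl)oxy]-5-(methoxymethoxy)-3,7-dimethyloct-6-enoic acid | OC(=O)C[C@H](C)C[C@H](OCOC)/C=C(\C)CO[Si](C)(C)C(C)(C)C | intermediate
13 | (3R,5S,6E)-8-[(tert-butyldimethylsilyl)oxy]-5-(methoxymethoxy)-3,7-dimethyloct-6-enoyl chloride | ClC(=O)C[C@H](C)C[C@H](OCOC)/C=C(\C)CO[Si](C)(C)C(C)(C)C | intermediate
14 | (3R,5S,6E)-8-[(tert-butyldimethylsilyl)oxy]-5-(methoxymethoxy)-3,7-dimethylocta-1,6-dien-1-one (ketene) | O=C=C[C@H](C)C[C@H](OCOC)/C=C(\C)CO[Si](C)(C)C(C)(C)C | intermediate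
15 | bicyclo[3.1.1]heptan-6-one with bridgeheads C4 and C11, carbonyl bridge C5, (1S)-OCH2OCH3 and (3R)-CH3 both on the side of the carbonyl bridge, C10-CH3 syn to the C1–C3 bridge and C10-CH2OTBS anti | O=C1[C@@H]2[C@H](C)C[C@H](OCOC)[C@H]1[C@]2(C)CO[Si](C)(C)C(C)(C)C | intermediate
16 | primary alcohol of 15 (C10-CH2OH) | O=C1[C@@H]2[C@H](C)C[C@H](OCOC)[C@H]1[C@]2(C)CO | intermediate
17 | C9 aldehyde of 16 (C10-CHO) | O=C1[C@@H]2[C@H](C)C[C@H](OCOC)[C@H]1[C@]2(C)C=O | intermediate
18 | O-diisopinocampheylboryl ether of 19 | O=C1[C@@H]2[C@H](C)C[C@H](OCOC)[C@H]1[C@]2(C)[C@H](OB([C@H]3C[C@H]4C[C@@H]([C@@H]3C)C4(C)C)[C@H]3C[C@H]4C[C@@H]([C@@H]3C)C4(C)C)CC=C | intermediate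
19 | (9R)-homoallylic alcohol: C10 of the bicyclic ketone carries (1R)-1-hydroxybut-3-enyl | O=C1[C@@H]2[C@H](C)C[C@H](OCOC)[C@H]1[C@]2(C)[C@H](O)CC=C | intermediate
20 | methacryloyl chloride | C=C(C)C(=O)Cl | starting material
21 | (9R)-methacrylate of 19 | O=C1[C@@H]2[C@H](C)C[C@H](OCOC)[C@H]1[C@]2(C)[C@H](OC(=O)C(C)=C)CC=C | intermediate
22 | bicyclic ketone bearing on C10 a (6R)-3-methyl-5,6-dihydro-2H-pyran-2-on-6-yl ring (C9 = ring C6) | O=C1[C@@H]2[C@H](C)C[C@H](OCOC)[C@H]1[C@]2(C)[C@H]3CC=C(C)C(=O)O3 | intermediate
23 | key-step precursor: bicyclo[3.1.1]heptan-6-one bearing on C10 a (9R)-3-methyltetrahydropyran-2-one, both epimers at the lactone α-carbon C6 | O=C1[C@@H]2[C@H](C)C[C@H](OCOC)[C@H]1[C@]2(C)[C@H]3CCC(C)C(=O)O3 | intermediate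
24 | lithium enolate of 23 (C6=C(OLi)O) | O=C1[C@@H]2[C@H](C)C[C@H](OCOC)[C@H]1[C@]2(C)[C@H]3CCC(C)=C(O[Li])O3 | intermediate
25 | lithium C5-alkoxide of 26 | O=C4O[C@@H]1CC[C@@]4(C)[C@@]2(O[Li])[C@@H]3[C@H](C)C[C@H](OCOC)[C@H]2[C@@]31C | intermediate
26 | key-step product: longipinane carbocycle with C5-OH syn to the C1–C3 bridge, lactone bridge C6–CO–O–C9 on the C11 side, C6-CH3, (1S)-OMOM, (3R)-CH3, (9R) | O=C4O[C@@H]1CC[C@@]4(C)[C@@]2(O)[C@@H]3[C@H](C)C[C@H](OCOC)[C@H]2[C@@]31C | intermediate
27 | potassium C5-alkoxide of 26 | O=C4O[C@@H]1CC[C@@]4(C)[C@@]2(O[K])[C@@H]3[C@H](C)C[C@H](OCOC)[C@H]2[C@@]31C | intermediate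
28 | potassium C5-O-xanthate of 26 | O=C4O[C@@H]1CC[C@@]4(C)[C@@]2(OC(=S)S[K])[C@@H]3[C@H](C)C[C@H](OCOC)[C@H]2[C@@]31C | intermediate
29 | C5 O-alkyl S-methyl xanthate of 26 | O=C4O[C@@H]1CC[C@@]4(C)[C@@]2(OC(=S)SC)[C@@H]3[C@H](C)C[C@H](OCOC)[C@H]2[C@@]31C | intermediate
30 | C5-deoxy lactone: C5-H syn to the C1–C3 bridge, otherwise as 26 | O=C4O[C@@H]1CC[C@@]4(C)[C@H]2[C@@H]3[C@H](C)C[C@H](OCOC)[C@H]2[C@@]31C | intermediate
31 | longipinane diol: (9R)-OH and C6-CH2OH cis across the seven-membered ring, (1S)-OMOM | O[C@@H]1CC[C@](C)(CO)[C@H]2[C@@H]3[C@H](C)C[C@H](OCOC)[C@H]2[C@@]31C | intermediate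
32 | (E)-2-methylbut-2-enoyl chloride (tigloyl chloride) | C/C=C(\C)C(=O)Cl | starting material
33 | C6-CH2 (E)-2-methylbut-2-enoate of 31 with free (9R)-OH | O[C@@H]1CC[C@](C)(COC(=O)/C(C)=C/C)[C@H]2[C@@H]3[C@H](C)C[C@H](OCOC)[C@H]2[C@@]31C | intermediate
34 | (Z)-2-methylbut-2-enoic acid (angelic acid) | C/C=C(/C)C(=O)O | starting material
35 | (Z)-2-methylbut-2-enoic 2,4,6-trichlorobenzoic anhydride | C/C=C(/C)C(=O)OC(=O)c1c(Cl)cc(Cl)cc1Cl | intermediate
36 | (9R)-angelate C6-CH2 tiglate with (1S)-OMOM | C/C=C(/C)C(=O)O[C@@H]1CC[C@](C)(COC(=O)/C(C)=C/C)[C@H]2[C@@H]3[C@H](C)C[C@H](OCOC)[C@H]2[C@@]31C | intermediate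
37 | (1S)-alcohol of 36 | C/C=C(/C)C(=O)O[C@@H]1CC[C@](C)(COC(=O)/C(C)=C/C)[C@H]2[C@@H]3[C@H](C)C[C@H](O)[C@H]2[C@@]31C | intermediate
38 | CNP0276938.2: (3R,4S,5S,6S,9R,10R,11R)-9-angeloyloxy-6-(tigloyloxymethyl)longipinan-1-one (longipinane locants) | C/C=C(/C)C(=O)O[C@@H]1CC[C@](C)(COC(=O)/C(C)=C/C)[C@H]2[C@@H]3[C@H](C)CC(=O)[C@H]2[C@@]31C | target

Total step count: 21. Longest linear sequence: 21 steps (1 → 38); 5, 20, 32 and 34 enter as purchased building blocks.

Steps most likely to fail

Step 14. The aldol addition may revert to enolate and ketone before the quench, or the enolate may condense intermolecularly. The fallback sets out from 23: LiN(SiMe3)2 is added to 23 and Me3SiCl in THF at −78 °C (internal quench) to give the trimethylsilyl ketene acetal F1. F1 is then closed by a Lewis-acid-promoted Mukaiyama aldol addition (BF3·OEt2, CH2Cl2, −78 °C), in which the carbonyl is activated and the adduct is held as a boron aldolate that cannot revert. Aqueous work-up returns the route at 26.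

Step 7. The cycloaddition may be sluggish because the alkene is deactivated by two allylic oxygens, so that ketene dimerisation takes over, or the facial selectivity may be insufficient. The fallback sets out from 12: coupling with pyrrolidine (EDC·HCl, HOBt, CH2Cl2) gives the pyrrolidine amide F2. Tf2O and 2,4,6-collidine in 1,2-dichloroethane at 80 °C convert F2 into the far more electrophilic keteniminium ion, whose intramolecular [2+2] cycloaddition should give the cyclobutaniminium triflate F3. Hydrolysis with aqueous NaHCO3 returns the route at 15.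

Step 15. The crowded tertiary alkoxide may fail to add to CS2, or it may open by retro-aldol cleavage once formed. The fallback sets out from 26 and avoids the alkoxide: Me2BBr (CH2Cl2, −78 °C) removes the acetal to give the diol F4, whose C1 and C5 hydroxyls are syn on the six-membered ring. 1,1'-Thiocarbonyldiimidazole with DMAP in toluene at 110 °C acylates the accessible secondary hydroxyl and closes the cyclic thionocarbonate F5 intramolecularly. Bu3SnH/AIBN (toluene, 110 °C) should cleave the C5–O bond toward the tertiary radical and, after hydrolytic work-up, give the hydroxy lactone F6; MOMCl/i-Pr2NEt returns the route at 30. The weak point of this fallback is that scission toward the secondary C1 radical could compete.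

Further compounds
F1 | step 14 | trimethylsilyl ketene acetal of 23 | O=C1[C@@H]2[C@H](C)C[C@H](OCOC)[C@H]1[C@]2(C)[C@H]3CCC(C)=C(O[Si](C)(C)C)O3
F2 | step 7 | pyrrolidine amide of 12 | O=C(C[C@H](C)C[C@H](OCOC)/C=C(\C)CO[Si](C)(C)C(C)(C)C)N1CCCC1
F3 | step 7 | N-pyrrolidinium cyclobutaniminium triflate corresponding to 15 | C1CC[N+](C1)=C2[C@@H]3[C@H](C)C[C@H](OCOC)[C@H]2[C@]3(C)CO[Si](C)(C)C(C)(C)C.[O-]S(=O)(=O)C(F)(F)F
F4 | step 15 | C1,C5-diol lactone (26 without the acetal) | O=C4O[C@@H]1CC[C@@]4(C)[C@@]2(O)[C@@H]3[C@H](C)C[C@H](O)[C@H]2[C@@]31C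
F5 | step 15 | cyclic C1,C5-thionocarbonate of F4 | O=C4O[C@@H]1CC[C@@]4(C)[C@@]2(OC5=S)[C@@H]3[C@H](C)C[C@H](O5)[C@H]2[C@@]31C
F6 | step 15 | C1-hydroxy C5-deoxy lactone | O=C4O[C@@H]1CC[C@@]4(C)[C@H]2[C@@H]3[C@H](C)C[C@H](O)[C@H]2[C@@]31C
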